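After 5.0 h of stirring, I wanted to know which of starting material, open intermediate and target held the most of the charge in three flasks that differed in second catalyst.

    starting material + free catalyst ⇌ free catalyst + open intermediate (K1 = 2.7, k1 = 60 M⁻¹ h⁻¹)
    second catalyst + open intermediate ⇌ catalyst intermediate (K2 = 0.10 M⁻¹, k2 = 13 M⁻¹ h⁻¹)
    coupling partner + catalyst intermediate → second catalyst + target (k3 = 62 M⁻¹ h⁻¹)
    second catalyst + target ⇌ idle complex (K4 = 0.15 M⁻¹, k4 = 0.95 M⁻¹ h⁻¹)

| flask | starting material | coupling partner | free catalyst | second catalyst | time |
|---|---|---|---|---|---|
| spring | 0.59 M | 0.649 M | 2.9 mM | 59 mM | 5.0 h |
| dusk | 0.59 M | 0.649 M | 2.9 mM | 77 mM | 5.0 h |
| noon | 0.59 M | 0.649 M | 2.9 mM | 100 mM | 5.0 h |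

* which of these there is most of at the end, counted by the starting material in it, spring (starting material / open intermediate / target)
* which of these there is most of at the end, counted by the starting material in it, dusk (starting material / open intermediate / target)
* which of these there is most of at the end, counted by the starting material in it, noon (starting material / open intermediate / target)
* how much there is at the end of the one of these that leads, in percent of the starting material charged: spring
* how much there is at the end of the one of these that leads, in percent of the starting material charged: dusk
* how much there is at the end of the one of these that leads, in percent of the starting material charged: noon

- for target the idle complex is counted in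
- run time (spring): 5.0 h

Free catalyst stands on both sides of step 1, so it stays at its charge, and step 1 is pseudo-first-order: each hour a fraction 0.174 h⁻¹ of the starting material goes over to open intermediate, and a fraction 0.0644 h⁻¹ of the open intermediate comes back. I called the forward rate constant of step 1 times free catalyst times time the first-step clock, and it read 0.870 for this run.

The clock gave two edges for the fraction of starting material left. With nothing coming back, that fraction is exp(-x), or 41.9%. With open intermediate never leaving, step 1 relaxes towards 27.0% at the sum of both rates, which leaves 49.2%. Second catalyst enters neither edge.

Between the edges the contest is between the way back and the drain onward. With coupling partner as charged, step 3 alone gives catalyst intermediate a half-life of 1.0 min in spring, but catalyst intermediate also falls back by step 2 at 130 h⁻¹, faster than the 40.2 h⁻¹ of step 3, so a share 0.236 of it goes on to target. The net drain is therefore 0.181 h⁻¹ in spring and 0.307 h⁻¹ in noon, more than the way back, and 1.04 to 1.76 times the feed. So I expected open intermediate and target to share the remaining 58.1% or less. To pass starting material, one of them would need 0.721 of that remainder. I committed to starting material leading in each flask, inside my range, which is not a single number.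

The forecast named starting material in spring, starting material in dusk and starting material in noon, at 47%, 46.5% and 46%, holding that “its level barely depends on the second catalyst loading”.

The simulation gave starting material as the leader at 47.3% in spring, 46.9% in dusk and 46.5% in noon, each more than 41.9% and less than 49.2%, and the forecast held in each flask. From spring to noon, starting material fell by 0.80 percentage points while target rose from 19.1% to 26.7%. A neighbour of spring charged with 7.2 × 10⁻⁴ M of free catalyst had a clock of 0.216, which puts the edges at 80.6% and 81.3%, and that neighbour ended with 81.1% of its starting material.

(The numbers are made up; what happens was integrated by code.)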